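**Retrosynthetic overview**
1. Target 15 comes from 14 by one hydrogenolysis that removes ten O-benzyl groups and two blocking bromine atoms; 14 comes from phenol 13 and acid 9 (4'-O-galloylation), and 13 from 12 by loss of the 4'-O-(4-methoxybenzyl) group.
2. Key disconnection of 12: ring C is opened at C4–C3 and O1–C2, giving ortho-quinone methide 11 (ring A, from salicyl alcohol 4) and the (Z)-enol gallate 10 (ring B, C2, C3 and the 3-O-galloyl ester already in place); the forward reaction is a catalytic asymmetric oxa-[4+2] cycloaddition.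
3. Enabling feature: on the phloroglucinol ring A, O1 (on C8a) stands ortho to the C4 methylene (on C4a), an ortho-hydroxybenzyl unit that is a masked heterodiene C4=C4a–C8a=O1; C2 is benzylic to the electron-rich ring B, C3 carries only an acyloxy group, and the 2,3-cis arrangement maps onto a Z alkene.
4. 10 comes from aryl alkyne 8 and 9 (ruthenium-catalysed anti-Markovnikov, Z-selective addition), 8 from aldehyde 5; 4 comes from aldehyde 1 (benzylation, bromination of the future C6 and C8 as blocking groups, reduction).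
5. Ring order: rings A, B and both galloyl rings are bought; ring C is the only ring made (step 8).

Key step: step 8

Remark (assumption): the sense of induction of the chiral phosphoric acid in step 8 cannot be derived from precedent; the route is written for the enantiomer of the acid that proves to favour the (2R,3R) series. Compounds 1, 5 and 9 are taken as commercial.

**Step 1**
Reactants: 1 2,4,6-trihydroxybenzaldehyde
Product: 2 4,6-bis(benzyloxy)-2-hydroxybenzaldehyde
Conditions: BnBr (2.05 equiv), K2CO3, DMF, rt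
Reagents that add atoms: benzyl bromide, BrCc1ccccc1
Why: Williamson ether synthesis; the hydroxyl that stays free is the one locked in the hydrogen bond to the formyl group and is the least nucleophilic, so two equivalents should cap the para oxygen and one of the two equivalent ortho oxygens.

**Step 2**
Reactants: 2 4,6-bis(benzyloxy)-2-hydroxybenzaldehyde
Product: 3 4,6-bis(benzyloxy)-3,5-dibromo-2-hydroxybenzaldehyde
Conditions: NBS (2.05 equiv), MeCN, 0 °C to rt, dark
Reagents that add atoms: N-bromosuccinimide, O=C1CCC(=O)N1Br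
Why: Electrophilic aromatic bromination at the only two free positions of the phloroglucinol ring, each activated by three oxygen donors, installs the blocking groups that become C6–Br and C8–Br.

**Step 3**
Reactants: 3 4,6-bis(benzyloxy)-3,5-dibromo-2-hydroxybenzaldehyde
Product: 4 3,5-bis(benzyloxy)-2,4-dibromo-6-(hydroxymethyl)phenol
Conditions: NaBH4, THF/MeOH, 0 °C; aq. NH4Cl
Reagents that add atoms: none
Why: Borohydride reduction of the aldehyde to the benzylic alcohol leaves aryl bromides and benzyl ethers untouched, and the cold, near-neutral work-up should avoid premature loss of water from the salicyl alcohol.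

**Step 4**
Reactants: 5 3,4,5-trihydroxybenzaldehyde
Product: 6 3,5-dihydroxy-4-[(4-methoxybenzyl)oxy]benzaldehyde
Conditions: 4-methoxybenzyl chloride (1.05 equiv), NaHCO3, NaI (cat.), DMF, 30 °C
Reagents that add atoms: 4-methoxybenzyl chloride, COc1ccc(CCl)cc1
Why: Chemoselective Williamson alkylation with a weak base; only the most acidic hydroxyl (para to the formyl group) is ionised, a selectivity with close precedent in the 4-O-benzylation of the same aldehyde.

**Step 5**
Reactants: 6 3,5-dihydroxy-4-[(4-methoxybenzyl)oxy]benzaldehyde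
Product: 7 3,5-bis(benzyloxy)-4-[(4-methoxybenzyl)oxy]benzaldehyde
Conditions: BnBr (2.3 equiv), K2CO3, DMF, rt
Reagents that add atoms: benzyl bromide, BrCc1ccccc1
Why: Williamson etherification of the two remaining phenols.

**Step 6**
Reactants: 7 3,5-bis(benzyloxy)-4-[(4-methoxybenzyl)oxy]benzaldehyde
Product: 8 1,3-bis(benzyloxy)-5-ethynyl-2-[(4-methoxybenzyl)oxy]benzene
Conditions: dimethyl (1-diazo-2-oxopropyl)phosphonate, K2CO3, MeOH/THF, rt
Reagents that add atoms: dimethyl (1-diazo-2-oxopropyl)phosphonate, COP(=O)(OC)C(=[N+]=[N-])C(C)=O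
Why: Seyferth–Gilbert homologation in the Ohira–Bestmann variant turns the non-enolisable aryl aldehyde into the terminal alkyne under mild carbonate conditions that the ethers tolerate.

**Step 7**
Reactants: 8 1,3-bis(benzyloxy)-5-ethynyl-2-[(4-methoxybenzyl)oxy]benzene; 9 3,4,5-tris(benzyloxy)benzoic acid
Product: 10 (Z)-2-{3,5-bis(benzyloxy)-4-[(4-methoxybenzyl)oxy]phenyl}ethenyl 3,4,5-tris(benzyloxy)benzoate
Conditions: Ru(η3-CH2C(CH3)CH2)2(Ph2P(CH2)4PPh2) (2 mol%), toluene, 50 °C
Reagents that add atoms: none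
Why: Ruthenium-catalysed anti-Markovnikov hydro-acyloxylation of a terminal alkyne through a ruthenium vinylidene; the carboxylate adds to the vinylidene α-carbon and stereospecific protonolysis should give the (Z)-enol ester, as this reaction type does for aryl acetylenes and benzoic acids.

**Step 8**
Reactants: 4 3,5-bis(benzyloxy)-2,4-dibromo-6-(hydroxymethyl)phenol; 10 (Z)-2-{3,5-bis(benzyloxy)-4-[(4-methoxybenzyl)oxy]phenyl}ethenyl 3,4,5-tris(benzyloxy)benzoate
Product: 12 (2R,3R)-5,7-bis(benzyloxy)-2-{3,5-bis(benzyloxy)-4-[(4-methoxybenzyl)oxy]phenyl}-6,8-dibromochroman-3-yl 3,4,5-tris(benzyloxy)benzoate, via ortho-quinone methide 11 (not isolated)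
Conditions: TRIP [3,3'-bis(2,4,6-triisopropylphenyl)-1,1'-binaphthyl-2,2'-diyl hydrogen phosphate] (10 mol%, the enantiomer that gives 12), 5 Å MS, PhCF3, 40 °C; 4 added slowly to 10 (1.5 equiv)
Reagents that add atoms: none
Why: Proposed new method: the chiral phosphoric acid dehydrates 4 to the hydrogen-bonded ortho-quinone methide 11 (C4=C4a–C8a=O1), which the Z-enol ester 10 should capture in an asynchronous, concerted inverse-electron-demand oxa-Diels–Alder reaction in which C4–C3 bonding leads and O1–C2 bonding follows, the developing positive charge at C2 being carried by the para-alkoxyaryl ring B. The closest known reaction types are the chiral phosphoric acid-catalysed [4+2] cycloaddition of ortho-quinone methides, made in situ from ortho-hydroxybenzyl alcohols, with styrenes and enol-type alkenes, and the thermal ortho-quinone methide/propenylbenzene cycloaddition that gives 2-aryl-3-substituted chromans with retention of alkene geometry. Ring C (O1–C2–C3–C4–C4a–C8a) closes by intermolecular [4+2] cycloaddition, four atoms from 11 and two from 10. The 2,3-cis relationship follows from suprafacial addition to the Z alkene, which keeps the C2 aryl group and the C3 oxygen on the same face, and the absolute configuration (2R,3R) is to be set by the chiral phosphate, which is hydrogen-bonded to O1 and shields one enantiotopic face of the alkene as it approaches C4. The step needs regioselectivity (C4 to the acyloxy-bearing carbon, O1 to the benzylic carbon), secured because the 4-alkoxyaryl group stabilises charge at C2 far better than the acyloxy group does at C3. It also needs chemoselectivity against self-condensation, secured by the bromine atoms at C6 and C8, which block every nucleophilic ring position of ring A in 4 and in 12 and make 11 more electrophilic, and by the slow addition of 4.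

**Step 9**
Reactants: 12 (2R,3R)-5,7-bis(benzyloxy)-2-{3,5-bis(benzyloxy)-4-[(4-methoxybenzyl)oxy]phenyl}-6,8-dibromochroman-3-yl 3,4,5-tris(benzyloxy)benzoate
Product: 13 (2R,3R)-5,7-bis(benzyloxy)-2-[3,5-bis(benzyloxy)-4-hydroxyphenyl]-6,8-dibromochroman-3-yl 3,4,5-tris(benzyloxy)benzoate
Conditions: TFA/CH2Cl2 (1:10), anisole (10 equiv), 0 °C
Reagents that add atoms: none
Why: Acidolysis of the 4-methoxybenzyl aryl ether (SN1 loss of the stabilised benzylic cation, trapped by anisole in a Friedel–Crafts alkylation) is much faster than cleavage of plain benzyl ethers, and the fully substituted ring A cannot be alkylated.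

**Step 10**
Reactants: 13 (2R,3R)-5,7-bis(benzyloxy)-2-[3,5-bis(benzyloxy)-4-hydroxyphenyl]-6,8-dibromochroman-3-yl 3,4,5-tris(benzyloxy)benzoate; 9 3,4,5-tris(benzyloxy)benzoic acid
Product: 14 (2R,3R)-5,7-bis(benzyloxy)-2-{3,5-bis(benzyloxy)-4-[3,4,5-tris(benzyloxy)benzoyloxy]phenyl}-6,8-dibromochroman-3-yl 3,4,5-tris(benzyloxy)benzoate
Conditions: DCC, DMAP (0.2 equiv), CH2Cl2, 0 °C to rt
Reagents that add atoms: none
Why: Steglich esterification of the hindered phenol under near-neutral, cold conditions, which should avoid phenoxide-driven opening of ring C and so keep C2 from epimerising.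

**Step 11**
Reactants: 14 (2R,3R)-5,7-bis(benzyloxy)-2-{3,5-bis(benzyloxy)-4-[3,4,5-tris(benzyloxy)benzoyloxy]phenyl}-6,8-dibromochroman-3-yl 3,4,5-tris(benzyloxy)benzoate
Product: 15 epigallocatechin 3,4'-di-O-gallate
Conditions: H2 (1 atm), Pd(OH)2/C, NaOAc (2.2 equiv), THF/MeOH, rt
Reagents that add atoms: none
Why: Palladium-catalysed hydrogenolysis of the ten O-benzyl groups together with hydrodehalogenation of the two aryl bromides, acetate buffering the hydrogen bromide so that the aryl gallate should neither migrate nor cleave; the benzylic C2–O1 bond and both stereocentres are not touched under these conditions.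

**Compound list**
1 | 2,4,6-trihydroxybenzaldehyde | O=Cc1c(O)cc(O)cc1O | starting material
2 | 4,6-bis(benzyloxy)-2-hydroxybenzaldehyde | O=Cc1c(O)cc(OCc2ccccc2)cc1OCc1ccccc1 | intermediate
3 | 4,6-bis(benzyloxy)-3,5-dibromo-2-hydroxybenzaldehyde | O=Cc1c(O)c(Br)c(OCc2ccccc2)c(Br)c1OCc1ccccc1 | intermediate
4 | 3,5-bis(benzyloxy)-2,4-dibromo-6-(hydroxymethyl)phenol | OCc1c(O)c(Br)c(OCc2ccccc2)c(Br)c1OCc1ccccc1 | intermediate
5 | 3,4,5-trihydroxybenzaldehyde | O=Cc1cc(O)c(O)c(O)c1 | starting material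
6 | 3,5-dihydroxy-4-[(4-methoxybenzyl)oxy]benzaldehyde | O=Cc1cc(O)c(OCc2ccc(OC)cc2)c(O)c1 | intermediate
7 | 3,5-bis(benzyloxy)-4-[(4-methoxybenzyl)oxy]benzaldehyde | O=Cc1cc(OCc2ccccc2)c(OCc2ccc(OC)cc2)c(OCc2ccccc2)c1 | intermediate
8 | 1,3-bis(benzyloxy)-5-ethynyl-2-[(4-methoxybenzyl)oxy]benzene | C#Cc1cc(OCc2ccccc2)c(OCc2ccc(OC)cc2)c(OCc2ccccc2)c1 | intermediate
9 | 3,4,5-tris(benzyloxy)benzoic acid | OC(=O)c1cc(OCc2ccccc2)c(OCc2ccccc2)c(OCc2ccccc2)c1 | starting material
10 | (Z)-2-{3,5-bis(benzyloxy)-4-[(4-methoxybenzyl)oxy]phenyl}ethenyl 3,4,5-tris(benzyloxy)benzoate | O=C(O/C=C\c1cc(OCc2ccccc2)c(OCc2ccc(OC)cc2)c(OCc2ccccc2)c1)c1cc(OCc2ccccc2)c(OCc2ccccc2)c(OCc2ccccc2)c1 | intermediate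
11 | ortho-quinone methide 3,5-bis(benzyloxy)-2,4-dibromo-6-methylidenecyclohexa-2,4-dien-1-one | C=C1C(=O)C(Br)=C(OCc2ccccc2)C(Br)=C1OCc1ccccc1 | intermediate
12 | (2R,3R)-5,7-bis(benzyloxy)-2-{3,5-bis(benzyloxy)-4-[(4-methoxybenzyl)oxy]phenyl}-6,8-dibromochroman-3-yl 3,4,5-tris(benzyloxy)benzoate | COc1ccc(COc2c(OCc3ccccc3)cc([C@H]3Oc4c(Br)c(OCc5ccccc5)c(Br)c(OCc5ccccc5)c4C[C@H]3OC(=O)c3cc(OCc4ccccc4)c(OCc4ccccc4)c(OCc4ccccc4)c3)cc2OCc2ccccc2)cc1 | intermediate
13 | (2R,3R)-5,7-bis(benzyloxy)-2-[3,5-bis(benzyloxy)-4-hydroxyphenyl]-6,8-dibromochroman-3-yl 3,4,5-tris(benzyloxy)benzoate | Oc1c(OCc2ccccc2)cc([C@H]2Oc3c(Br)c(OCc4ccccc4)c(Br)c(OCc4ccccc4)c3C[C@H]2OC(=O)c2cc(OCc3ccccc3)c(OCc3ccccc3)c(OCc3ccccc3)c2)cc1OCc1ccccc1 | intermediate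
14 | (2R,3R)-5,7-bis(benzyloxy)-2-{3,5-bis(benzyloxy)-4-[3,4,5-tris(benzyloxy)benzoyloxy]phenyl}-6,8-dibromochroman-3-yl 3,4,5-tris(benzyloxy)benzoate | O=C(Oc1c(OCc2ccccc2)cc([C@H]2Oc3c(Br)c(OCc4ccccc4)c(Br)c(OCc4ccccc4)c3C[C@H]2OC(=O)c2cc(OCc3ccccc3)c(OCc3ccccc3)c(OCc3ccccc3)c2)cc1OCc1ccccc1)c1cc(OCc2ccccc2)c(OCc2ccccc2)c(OCc2ccccc2)c1 | intermediate
15 | epigallocatechin 3,4'-di-O-gallate, (2R,3R) | O=C(Oc1c(O)cc([C@H]2Oc3cc(O)cc(O)c3C[C@H]2OC(=O)c2cc(O)c(O)c(O)c2)cc1O)c1cc(O)c(O)c(O)c1 | target

**Step count and risks**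
Total step count: 11. Longest linear sequence: 8 steps (steps 4 to 11, from 5).

Steps most likely to fail:

1. Step 8. The ortho-quinone methide may be consumed by self-addition before it meets the hindered Z alkene, the chiral acid may discriminate the two alkene faces poorly, or acid-induced Z/E isomerisation may erode the cis relationship. The fallback sets out from aldehydes 7 and 3 and comes back at 12; it replaces the cycloaddition by a condensation that makes the same two ring bonds and puts the stereocontrol into a later reduction.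
   - Aldehyde 7 would be condensed with nitromethane (NH4OAc, MeNO2, 90 °C; Henry condensation) to (E)-1,3-bis(benzyloxy)-2-[(4-methoxybenzyl)oxy]-5-(2-nitroethenyl)benzene F1.
   - Salicylaldehyde 3 and F1 would be joined by the DABCO-mediated oxa-Michael/Henry condensation (MeCN, 60 °C) to racemic 5,7-bis(benzyloxy)-2-{3,5-bis(benzyloxy)-4-[(4-methoxybenzyl)oxy]phenyl}-6,8-dibromo-3-nitro-2H-chromene F2.
   - Buffered TiCl3 (aq. NH4OAc, THF, rt) should reduce and hydrolyse the nitroalkene to racemic 5,7-bis(benzyloxy)-2-{3,5-bis(benzyloxy)-4-[(4-methoxybenzyl)oxy]phenyl}-6,8-dibromochroman-3-one F3.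
   - Asymmetric transfer hydrogenation under dynamic kinetic resolution should give (2R,3R)-5,7-bis(benzyloxy)-2-{3,5-bis(benzyloxy)-4-[(4-methoxybenzyl)oxy]phenyl}-6,8-dibromochroman-3-ol F4. The catalyst would be RuCl(η6-p-cymene)[TsNCH(Ph)CH(Ph)NH2], in the enantiomeric form that delivers the 3R carbinol, with HCO2H/Et3N in CH2Cl2 at rt. The labile C2 centre epimerises through the enol while hydride is delivered anti to the aryl group.
   - Steglich esterification of F4 with 9 (DCC, DMAP, CH2Cl2) would return to 12.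

2. Step 7. The bulky acid may add with the wrong regiochemistry, the Z geometry may erode, or the hindered electron-rich alkyne may inhibit the catalyst. The fallback sets out from alkyne 8 and comes back at 10; it forms the enol C–O bond by oxidative coupling instead of carboxylate addition.
   - Z-selective (formal trans) hydroboration of 8 with pinacolborane ([RhCl(C8H12)]2, P(i-Pr)3, Et3N, cyclohexane, rt) should give (Z)-2-(2-{3,5-bis(benzyloxy)-4-[(4-methoxybenzyl)oxy]phenyl}ethenyl)-4,4,5,5-tetramethyl-1,3,2-dioxaborolane F5.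
   - KHF2 (MeOH/H2O) would convert it into potassium (Z)-(2-{3,5-bis(benzyloxy)-4-[(4-methoxybenzyl)oxy]phenyl}ethenyl)trifluoroborate F6.
   - Copper-catalysed oxidative C–O coupling of F6 with acid 9 (Cu(OAc)2, DMAP, 4 Å MS, O2, CH2Cl2, rt; Chan–Lam type, retention of alkene geometry) would return to 10.

3. Step 11. Hydrodebromination may stay incomplete, or bromide may slow the catalyst so that long exposure costs the aryl ester or causes acyl migration on ring B. The fallback sets out from 14 and comes back at 15; it separates the two reductions.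
   - Homogeneous palladium-catalysed formate reduction of the two aryl bromides (Pd(OAc)2, PPh3, HCO2H/Et3N, DMF, 80 °C) should give (2R,3R)-5,7-bis(benzyloxy)-2-{3,5-bis(benzyloxy)-4-[3,4,5-tris(benzyloxy)benzoyloxy]phenyl}chroman-3-yl 3,4,5-tris(benzyloxy)benzoate F7.
   - Plain hydrogenolysis of F7 (H2, Pd(OH)2/C, THF/MeOH, rt) would then give 15.

**Further compounds**
F1 | step 8 | (E)-1,3-bis(benzyloxy)-2-[(4-methoxybenzyl)oxy]-5-(2-nitroethenyl)benzene | O=[N+]([O-])/C=C/c1cc(OCc2ccccc2)c(OCc2ccc(OC)cc2)c(OCc2ccccc2)c1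
F2 | step 8 | racemic 5,7-bis(benzyloxy)-2-{3,5-bis(benzyloxy)-4-[(4-methoxybenzyl)oxy]phenyl}-6,8-dibromo-3-nitro-2H-chromene | O=[N+]([O-])C1=Cc2c(OCc3ccccc3)c(Br)c(OCc3ccccc3)c(Br)c2OC1c1cc(OCc2ccccc2)c(OCc2ccc(OC)cc2)c(OCc2ccccc2)c1
F3 | step 8 | racemic 5,7-bis(benzyloxy)-2-{3,5-bis(benzyloxy)-4-[(4-methoxybenzyl)oxy]phenyl}-6,8-dibromochroman-3-one | O=C1Cc2c(OCc3ccccc3)c(Br)c(OCc3ccccc3)c(Br)c2OC1c1cc(OCc2ccccc2)c(OCc2ccc(OC)cc2)c(OCc2ccccc2)c1
F4 | step 8 | (2R,3R)-5,7-bis(benzyloxy)-2-{3,5-bis(benzyloxy)-4-[(4-methoxybenzyl)oxy]phenyl}-6,8-dibromochroman-3-ol | COc1ccc(COc2c(OCc3ccccc3)cc([C@H]3Oc4c(Br)c(OCc5ccccc5)c(Br)c(OCc5ccccc5)c4C[C@H]3O)cc2OCc2ccccc2)cc1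
F5 | step 7 | (Z)-2-(2-{3,5-bis(benzyloxy)-4-[(4-methoxybenzyl)oxy]phenyl}ethenyl)-4,4,5,5-tetramethyl-1,3,2-dioxaborolane | COc1ccc(COc2c(OCc3ccccc3)cc(/C=C\B3OC(C)(C)C(C)(C)O3)cc2OCc2ccccc2)cc1
F6 | step 7 | potassium (Z)-(2-{3,5-bis(benzyloxy)-4-[(4-methoxybenzyl)oxy]phenyl}ethenyl)trifluoroborate | [K+].F[B-](F)(F)/C=C\c1cc(OCc2ccccc2)c(OCc2ccc(OC)cc2)c(OCc2ccccc2)c1
F7 | step 11 | (2R,3R)-5,7-bis(benzyloxy)-2-{3,5-bis(benzyloxy)-4-[3,4,5-tris(benzyloxy)benzoyloxy]phenyl}chroman-3-yl 3,4,5-tris(benzyloxy)benzoate | O=C(Oc1c(OCc2ccccc2)cc([C@H]2Oc3cc(OCc4ccccc4)cc(OCc4ccccc4)c3C[C@H]2OC(=O)c2cc(OCc3ccccc3)c(OCc3ccccc3)c(OCc3ccccc3)c2)cc1OCc1ccccc1)c1cc(OCc2ccccc2)c(OCc2ccccc2)c(OCc2ccccc2)c1
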